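## Retrosynthetic overview

1. The target is reached by removing two methoxymethyl (MOM) ethers from a ketone that already holds every carbon atom.
2. That ketone is disconnected at the bond between the carbonyl carbon and C6 of ring A. The enabling feature: C6 carries the ketone between the phenolic oxygens on C5 and C7, so ring A is an ortho-hydroxyaryl ketone. This is the retron of an aryne insertion into the acyl–oxygen bond of a carboxylic acid, in which the oxygen on C7 beside a C5≡C6 triple bond steers the carboxylate oxygen to C5 and the acyl group to C6.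
3. The aryne precursor (C6 silyl, C5 triflate, C7 OMOM) comes from phloroglucinol and 3-methylbut-2-enoic acid. The pyran ring is closed first as a chroman-4-one, whose chelated 5-OH differentiates the two phenols and directs iodine to C6; the carbonyl is then removed and iodine is exchanged for silicon by a retro-Brook shift.
4. The ring B acid comes from 3-bromo-4,5-dihydroxybenzaldehyde by 4-O-methylation, MOM protection, Stille prenylation and a two-carbon homologation.
5. Ring order: rings A and B are bought as arenes; the pyran ring is the only ring built (step 1), and the key step then joins the two halves.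

Key step: step 12

Remark: the target has no stereocentre, so none has to be set; the only stereo-element on the way is the E double bond of 17, removed in step 10. Compounds 1, 2 and 13 and all reagents named below are taken as commercially available.

## Route

Step 1
Reactants: 1 phloroglucinol (benzene-1,3,5-triol); 2 3-methylbut-2-enoic acid
Product: 3 5,7-dihydroxy-2,2-dimethylchroman-4-one
Conditions: P2O5, MeSO3H, 70 °C
Reagents that add atoms: none
Why: Friedel–Crafts acylation of the threefold-symmetric triol by the activated acid, followed by intramolecular oxa-Michael addition of the neighbouring phenol, should close the dimethylpyranone ring, and the symmetry of 1 allows only one product.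

Step 2
Reactants: 3 5,7-dihydroxy-2,2-dimethylchroman-4-one
Product: 4 5-hydroxy-7-(methoxymethoxy)-2,2-dimethylchroman-4-one
Conditions: MOMCl (1.1 equiv), iPr2NEt, CH2Cl2, 0 °C to rt
Reagents that add atoms: chloromethyl methyl ether (MOMCl), COCCl
Why: Williamson-type O-alkylation should occur only at the free, more acidic 7-OH, because the 5-OH is held in a hydrogen bond to the C4 carbonyl and is far less nucleophilic.

Step 3
Reactants: 4 5-hydroxy-7-(methoxymethoxy)-2,2-dimethylchroman-4-one
Product: 5 5-hydroxy-6-iodo-7-(methoxymethoxy)-2,2-dimethylchroman-4-one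
Conditions: NIS (1.05 equiv), DMF, rt, dark
Reagents that add atoms: N-iodosuccinimide, O=C1CCC(=O)N1I
Why: Electrophilic aromatic iodination under neutral conditions should go ortho to the chelated 5-OH, at C6, as it does for 5-hydroxy-7-alkoxyflavones, and any C8 iodide could not pass on silicon in step 5 and so cannot lead to a wrong aryne.

Step 4
Reactants: 5 5-hydroxy-6-iodo-7-(methoxymethoxy)-2,2-dimethylchroman-4-one
Product: 8 6-iodo-7-(methoxymethoxy)-2,2-dimethylchroman-5-ol, via aryl ethyl carbonate 6 (not isolated), via ortho-quinone methide 7 (not isolated)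
Conditions: ClCO2Et, Et3N, THF, 0 °C; then NaBH4, H2O, 0 °C to rt
Reagents that add atoms: none
Why: Reductive deoxygenation of an ortho-acylphenol through its ethyl carbonate: borohydride reduces the ketone of 6, the benzylic alkoxide takes over the carbonate and is expelled to give ortho-quinone methide 7, and 1,4-addition of hydride should give the ortho-alkylphenol while the aryl iodide and the MOM ether stay untouched.

Step 5
Reactants: 8 6-iodo-7-(methoxymethoxy)-2,2-dimethylchroman-5-ol
Product: 12 7-(methoxymethoxy)-2,2-dimethyl-6-(trimethylsilyl)chroman-5-yl trifluoromethanesulfonate, via trimethylsilyl ether 9 (not isolated), via aryllithium 10 (not isolated), via lithium phenoxide 11 (not isolated)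
Conditions: (Me3Si)2NH, THF, reflux, then evaporate; n-BuLi, THF, −78 °C; Tf2O, −78 °C to rt
Reagents that add atoms: hexamethyldisilazane, C[Si](C)(C)N[Si](C)(C)C; trifluoromethanesulfonic anhydride, O=S(=O)(OS(=O)(=O)C(F)(F)F)C(F)(F)F
Why: This is the standard one-pot entry to ortho-silylaryl triflates from ortho-halophenols: O-silylation, fast iodine–lithium exchange, retro-Brook rearrangement (1,3 shift of silicon from oxygen to the C6 carbanion) and O-triflation of the freed phenoxide, which should fix silicon at C6 and the leaving group at C5.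

Step 6
Reactants: 13 3-bromo-4,5-dihydroxybenzaldehyde
Product: 14 3-bromo-5-hydroxy-4-methoxybenzaldehyde
Conditions: MeI (1.0 equiv), Li2CO3, DMF, 40 °C
Reagents that add atoms: iodomethane, CI
Why: With one equivalent of a weak base only the more acidic 4-OH (para to the aldehyde, ortho to bromine) is deprotonated, so O-methylation should be selective for that oxygen, as known for 3,4-dihydroxybenzaldehydes.

Step 7
Reactants: 14 3-bromo-5-hydroxy-4-methoxybenzaldehyde
Product: 15 3-bromo-4-methoxy-5-(methoxymethoxy)benzaldehyde
Conditions: MOMCl, iPr2NEt, CH2Cl2, 0 °C to rt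
Reagents that add atoms: chloromethyl methyl ether (MOMCl), COCCl
Why: Williamson-type O-alkylation of the only remaining phenol should mask it so that it cannot compete as a nucleophile for the aryne in step 12.

Step 8
Reactants: 15 3-bromo-4-methoxy-5-(methoxymethoxy)benzaldehyde
Product: 16 4-methoxy-3-(methoxymethoxy)-5-(3-methylbut-2-enyl)benzaldehyde
Conditions: tributyl(3-methylbut-2-enyl)stannane (1.3 equiv), Pd(PPh3)4 (5 mol %), DMF, 100 °C
Reagents that add atoms: tributyl(3-methylbut-2-enyl)stannane, CCCC[Sn](CCCC)(CCCC)CC=C(C)C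
Why: Stille coupling: zerovalent palladium inserts into the C–Br bond, the allyl group is transferred from tin, and reductive elimination at the less substituted allyl terminus should give the linear prenyl arene, with aldehyde and MOM ether tolerated.

Step 9
Reactants: 16 4-methoxy-3-(methoxymethoxy)-5-(3-methylbut-2-enyl)benzaldehyde
Product: 17 methyl (E)-3-[4-methoxy-3-(methoxymethoxy)-5-(3-methylbut-2-enyl)phenyl]prop-2-enoate
Conditions: (MeO)2P(O)CH2CO2Me, NaH, THF, 0 °C to rt
Reagents that add atoms: trimethyl phosphonoacetate, COC(=O)CP(=O)(OC)OC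
Why: Horner–Wadsworth–Emmons olefination with a stabilised phosphonate anion should give the E enoate and add the two carbons of the chain.

Step 10
Reactants: 17 methyl (E)-3-[4-methoxy-3-(methoxymethoxy)-5-(3-methylbut-2-enyl)phenyl]prop-2-enoate
Product: 18 methyl 3-[4-methoxy-3-(methoxymethoxy)-5-(3-methylbut-2-enyl)phenyl]propanoate
Conditions: Mg turnings, MeOH, 0 °C to rt
Reagents that add atoms: none
Why: Dissolving-metal conjugate reduction by single-electron transfer is limited to the aryl-conjugated enoate, so the isolated trisubstituted prenyl alkene should survive.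

Step 11
Reactants: 18 methyl 3-[4-methoxy-3-(methoxymethoxy)-5-(3-methylbut-2-enyl)phenyl]propanoate
Product: 19 3-[4-methoxy-3-(methoxymethoxy)-5-(3-methylbut-2-enyl)phenyl]propanoic acid
Conditions: LiOH, THF/MeOH/H2O, rt; then 1 M HCl to pH 4, 0 °C
Reagents that add atoms: lithium hydroxide, [Li+].[OH-]
Why: Saponification of an unhindered methyl ester, with cold acidification only to pH 4, should free the acid without touching the MOM ether or the prenyl group.

Step 12
Reactants: 12 7-(methoxymethoxy)-2,2-dimethyl-6-(trimethylsilyl)chroman-5-yl trifluoromethanesulfonate (1.3 equiv); 19 3-[4-methoxy-3-(methoxymethoxy)-5-(3-methylbut-2-enyl)phenyl]propanoic acid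
Product: 23 1-[5-hydroxy-7-(methoxymethoxy)-2,2-dimethylchroman-6-yl]-3-[4-methoxy-3-(methoxymethoxy)-5-(3-methylbut-2-enyl)phenyl]propan-1-one, via aryne 20 (not isolated), via aryl anion 21 (not isolated), via benzoxetene alkoxide 22 (not isolated)
Conditions: CsF (4 equiv), THF, 125 °C, sealed tube
Reagents that add atoms: none
Why: Fluoride attack on silicon of 12 expels triflate and generates aryne 20 (C5≡C6 of ring A); the cesium carboxylate of 19 adds through oxygen at C5, the C6 carbanion 21 attacks its own ester carbonyl, and the strained alkoxide 22 opens by C–O cleavage to the chelated phenoxide of 23, so the aryne is formally inserted into the acyl–oxygen bond of the acid and takes up the C5 oxygen and the C6 acyl group in one operation. The closest known reaction type is the fluoride-mediated addition of carboxylic acids to arynes from ortho-silylaryl triflates in hot THF, which gives ortho-hydroxyaryl ketones, including 2-hydroxy-6-alkoxyaryl ketones from 3-alkoxyarynes. No ring of the target is closed; the only ring formed is the transient four-membered ring of 22, closed by 4-exo-trig attack of the aryl anion on the ester carbonyl and reopened at once. No stereocentre is created. The step needs oxygen attack at C5 and not at C6: the methoxymethoxy group on C7 beside the triple bond withdraws inductively, distorts the aryne so that C5 is the more linear and electrophilic carbon, and stabilises the developing negative charge on C6, while the alkyl carbon C4a on the other flank is a weak, non-polarising neighbour. It also needs acyl transfer to outrun protonation of the aryl anion, which the aprotic medium, the high temperature and the four-centre intramolecular geometry should secure, and the phenol of ring B is masked as its MOM ether so that the carboxylate is the only oxygen nucleophile present.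

Step 13
Reactants: 23 1-[5-hydroxy-7-(methoxymethoxy)-2,2-dimethylchroman-6-yl]-3-[4-methoxy-3-(methoxymethoxy)-5-(3-methylbut-2-enyl)phenyl]propan-1-one
Product: 24 1-(5,7-dihydroxy-2,2-dimethylchroman-6-yl)-3-[3-hydroxy-4-methoxy-5-(3-methylbut-2-enyl)phenyl]propan-1-one (CNP0408176.0)
Conditions: HCl (1 M in MeOH), rt
Reagents that add atoms: none
Why: Acid-catalysed acetal cleavage should remove both MOM ethers, while the prenyl group of ring B has no ortho hydroxyl to cyclise onto (it lies between the methoxy carbon and a ring CH) and the chroman ether, aryl methyl ether and ketone are stable to dilute methanolic acid.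

## Compound list

1 | phloroglucinol (benzene-1,3,5-triol) | Oc1cc(O)cc(O)c1 | starting material
2 | 3-methylbut-2-enoic acid | CC(C)=CC(=O)O | starting material
3 | 5,7-dihydroxy-2,2-dimethylchroman-4-one | CC1(C)CC(=O)c2c(O)cc(O)cc2O1 | intermediate
4 | 5-hydroxy-7-(methoxymethoxy)-2,2-dimethylchroman-4-one | COCOc1cc(O)c2C(=O)CC(C)(C)Oc2c1 | intermediate
5 | 5-hydroxy-6-iodo-7-(methoxymethoxy)-2,2-dimethylchroman-4-one | COCOc1cc2OC(C)(C)CC(=O)c2c(O)c1I | intermediate
6 | ethyl 6-iodo-7-(methoxymethoxy)-2,2-dimethyl-4-oxochroman-5-yl carbonate | CCOC(=O)Oc1c(I)c(OCOC)cc2OC(C)(C)CC(=O)c12 | intermediate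
7 | 6-iodo-7-(methoxymethoxy)-2,2-dimethyl-2,3-dihydrochromen-5-one (ortho-quinone methide, C4=C4a) | O=C1C(I)=C(OCOC)C=C2OC(C)(C)CC=C12 | intermediate
8 | 6-iodo-7-(methoxymethoxy)-2,2-dimethylchroman-5-ol | COCOc1cc2OC(C)(C)CCc2c(O)c1I | intermediate
9 | [6-iodo-7-(methoxymethoxy)-2,2-dimethylchroman-5-yl]oxy-trimethylsilane | COCOc1cc2OC(C)(C)CCc2c(O[Si](C)(C)C)c1I | intermediate
10 | [7-(methoxymethoxy)-2,2-dimethyl-5-(trimethylsilyloxy)chroman-6-yl]lithium | COCOc1cc2OC(C)(C)CCc2c(O[Si](C)(C)C)c1[Li] | intermediate
11 | lithium 7-(methoxymethoxy)-2,2-dimethyl-6-(trimethylsilyl)chroman-5-olate | COCOc1cc2OC(C)(C)CCc2c([O-])c1[Si](C)(C)C.[Li+] | intermediate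
12 | 7-(methoxymethoxy)-2,2-dimethyl-6-(trimethylsilyl)chroman-5-yl trifluoromethanesulfonate | COCOc1cc2OC(C)(C)CCc2c(OS(=O)(=O)C(F)(F)F)c1[Si](C)(C)C | intermediate
13 | 3-bromo-4,5-dihydroxybenzaldehyde | O=Cc1cc(O)c(O)c(Br)c1 | starting material
14 | 3-bromo-5-hydroxy-4-methoxybenzaldehyde | COc1c(O)cc(C=O)cc1Br | intermediate
15 | 3-bromo-4-methoxy-5-(methoxymethoxy)benzaldehyde | COCOc1cc(C=O)cc(Br)c1OC | intermediate
16 | 4-methoxy-3-(methoxymethoxy)-5-(3-methylbut-2-enyl)benzaldehyde | COCOc1cc(C=O)cc(CC=C(C)C)c1OC | intermediate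
17 | methyl (E)-3-[4-methoxy-3-(methoxymethoxy)-5-(3-methylbut-2-enyl)phenyl]prop-2-enoate | COCOc1cc(/C=C/C(=O)OC)cc(CC=C(C)C)c1OC | intermediate
18 | methyl 3-[4-methoxy-3-(methoxymethoxy)-5-(3-methylbut-2-enyl)phenyl]propanoate | COCOc1cc(CCC(=O)OC)cc(CC=C(C)C)c1OC | intermediate
19 | 3-[4-methoxy-3-(methoxymethoxy)-5-(3-methylbut-2-enyl)phenyl]propanoic acid | COCOc1cc(CCC(=O)O)cc(CC=C(C)C)c1OC | intermediate
20 | 7-(methoxymethoxy)-2,2-dimethyl-5,6-didehydrochroman (aryne, C5≡C6) | COCOC1=CC2=C(CCC(C)(C)O2)C#C1 | intermediate
21 | cesium 5-{3-[4-methoxy-3-(methoxymethoxy)-5-(3-methylbut-2-enyl)phenyl]propanoyloxy}-7-(methoxymethoxy)-2,2-dimethylchroman-6-ide | COCOc1cc2OC(C)(C)CCc2c(OC(=O)CCc2cc(OCOC)c(OC)c(CC=C(C)C)c2)[c-]1.[Cs+] | intermediate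
22 | cesium alkoxide of the four-membered hemiketal (benzoxetene) bridging O5 and C6, carbinol carbon bearing the 2-arylethyl chain | [Cs+].[O-]C1(CCc2cc(OCOC)c(OC)c(CC=C(C)C)c2)Oc2c1c(OCOC)cc1OC(C)(C)CCc21 | intermediate
23 | 1-[5-hydroxy-7-(methoxymethoxy)-2,2-dimethylchroman-6-yl]-3-[4-methoxy-3-(methoxymethoxy)-5-(3-methylbut-2-enyl)phenyl]propan-1-one | COCOc1cc(CCC(=O)c2c(OCOC)cc3OC(C)(C)CCc3c2O)cc(CC=C(C)C)c1OC | intermediate
24 | 1-(5,7-dihydroxy-2,2-dimethylchroman-6-yl)-3-[3-hydroxy-4-methoxy-5-(3-methylbut-2-enyl)phenyl]propan-1-one (CNP0408176.0) | COc1c(O)cc(CCC(=O)c2c(O)cc3c(c2O)CCC(C)(C)O3)cc1CC=C(C)C | target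

## Step count and risks

Total step count: 13.
Longest linear sequence: 8 steps (steps 6 to 11, then 12 and 13). The ring A branch (steps 1 to 5) joins at step 12.

Steps most likely to fail:

Step 12. The aryl anion may be protonated before the acyl group shifts, stopping at the aryl ester. The carboxylate may also add at C6 instead of C5, or the aryne may be consumed by an ene reaction with the prenyl alkene or by the product phenoxide. The fallback forms the same two bonds stepwise by an anionic Fries rearrangement. It sets out from 8 and 19: esterification (EDC·HCl, DMAP, CH2Cl2, rt) should give the aryl ester 6-iodo-7-(methoxymethoxy)-2,2-dimethylchroman-5-yl 3-[4-methoxy-3-(methoxymethoxy)-5-(3-methylbut-2-enyl)phenyl]propanoate F1. Iodine–lithium exchange (n-BuLi, THF, −100 °C), which is faster than addition to the ester, should give the C6 aryllithium [7-(methoxymethoxy)-2,2-dimethyl-5-{3-[4-methoxy-3-(methoxymethoxy)-5-(3-methylbut-2-enyl)phenyl]propanoyloxy}chroman-6-yl]lithium F2. Its 1,3 shift of the acyl group from oxygen to carbon and aqueous work-up come back to the route at 23.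

Step 4. Acylation of the hindered, chelated phenol may be incomplete, or borohydride may strip the carbonate before the ketone is reduced, so that the sequence stalls at the ketone or the benzylic alcohol; the ortho-quinone methide may also dimerise. The fallback removes the carbonyl through a hydrazone and avoids the quinone methide. It sets out from 5: TsNHNH2, EtOH, reflux should give the tosylhydrazone N'-[5-hydroxy-6-iodo-7-(methoxymethoxy)-2,2-dimethylchroman-4-ylidene]-4-methylbenzenesulfonohydrazide F3. Reduction with catecholborane (CHCl3, 0 °C) and then NaOAc·3H2O at reflux, with loss of dinitrogen and sulfinate, comes back to the route at 8.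

Step 3. Iodination may take place at C8 or at both C6 and C8. The fallback places silicon on C6 by directed ortho-metalation, where only one position is open. It sets out from 4, which is deoxygenated under the conditions of step 4 through ethyl 7-(methoxymethoxy)-2,2-dimethyl-4-oxochroman-5-yl carbonate F4 and the ortho-quinone methide 7-(methoxymethoxy)-2,2-dimethyl-2,3-dihydrochromen-5-one F5 to 7-(methoxymethoxy)-2,2-dimethylchroman-5-ol F6. Carbamoylation (Et2NCOCl, NaH, THF) should give 7-(methoxymethoxy)-2,2-dimethylchroman-5-yl N,N-diethylcarbamate F7, whose only free ortho position is C6, which also lies beside the C7 OMOM group. Lithiation and silylation (s-BuLi, TMEDA, THF, −78 °C; Me3SiCl) should give 7-(methoxymethoxy)-2,2-dimethyl-6-(trimethylsilyl)chroman-5-yl N,N-diethylcarbamate F8. Reductive cleavage (LiAlH4, THF) should give 7-(methoxymethoxy)-2,2-dimethyl-6-(trimethylsilyl)chroman-5-ol F9, and triflation (Tf2O, pyridine, CH2Cl2, 0 °C) comes back to the route at 12.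

Further compounds
F1 | step 12 | 6-iodo-7-(methoxymethoxy)-2,2-dimethylchroman-5-yl 3-[4-methoxy-3-(methoxymethoxy)-5-(3-methylbut-2-enyl)phenyl]propanoate | COCOc1cc2OC(C)(C)CCc2c(OC(=O)CCc2cc(OCOC)c(OC)c(CC=C(C)C)c2)c1I
F2 | step 12 | [7-(methoxymethoxy)-2,2-dimethyl-5-{3-[4-methoxy-3-(methoxymethoxy)-5-(3-methylbut-2-enyl)phenyl]propanoyloxy}chroman-6-yl]lithium | COCOc1cc2OC(C)(C)CCc2c(OC(=O)CCc2cc(OCOC)c(OC)c(CC=C(C)C)c2)c1[Li]
F3 | step 4 | N'-[5-hydroxy-6-iodo-7-(methoxymethoxy)-2,2-dimethylchroman-4-ylidene]-4-methylbenzenesulfonohydrazide | COCOc1cc2OC(C)(C)CC(=NNS(=O)(=O)c3ccc(C)cc3)c2c(O)c1I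
F4 | step 3 | ethyl 7-(methoxymethoxy)-2,2-dimethyl-4-oxochroman-5-yl carbonate | CCOC(=O)Oc1cc(OCOC)cc2OC(C)(C)CC(=O)c12
F5 | step 3 | 7-(methoxymethoxy)-2,2-dimethyl-2,3-dihydrochromen-5-one (ortho-quinone methide, C4=C4a) | O=C1C=C(OCOC)C=C2OC(C)(C)CC=C12
F6 | step 3 | 7-(methoxymethoxy)-2,2-dimethylchroman-5-ol | COCOc1cc(O)c2CCC(C)(C)Oc2c1
F7 | step 3 | 7-(methoxymethoxy)-2,2-dimethylchroman-5-yl N,N-diethylcarbamate | CCN(CC)C(=O)Oc1cc(OCOC)cc2OC(C)(C)CCc12
F8 | step 3 | 7-(methoxymethoxy)-2,2-dimethyl-6-(trimethylsilyl)chroman-5-yl N,N-diethylcarbamate | CCN(CC)C(=O)Oc1c([Si](C)(C)C)c(OCOC)cc2OC(C)(C)CCc12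
F9 | step 3 | 7-(methoxymethoxy)-2,2-dimethyl-6-(trimethylsilyl)chroman-5-ol | COCOc1cc2OC(C)(C)CCc2c(O)c1[Si](C)(C)C
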